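**Retrosynthetic overview**
- Last step: one flask closes the 10-membered ring (C6–C7 bond, allyl-chromium addition to the C6 aldehyde) and then the γ-lactone (O6–C12); C6 and C7 are set there from C8.
- The (Z)-2-(bromomethyl)enoate (C7, C11–C13) comes from a Morita–Baylis–Hillman reaction on the C7 α-acyloxy aldehyde, then SN2' bromination.
- The ring-cis C1=C10 alkene with C14-OAc and C8-O-glycolate comes from an (E)-α-alkylidene-γ-lactone (HWE), reduced to a diol and acylated selectively.
- Chiral pool: C4 from (S)-citronellal; C8 from (S)-5-(hydroxymethyl)butyrolactone (from L-glutamic acid).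

Assumption: germacrane numbering is used (C6 = lactone carbinol, C8 = glycolate carbinol, C14 = acetoxymethyl carbon, C4 = methyl-bearing carbon); in this numbering the target is 4S,6S,7S,8S, with C2 and C9 cis on C1=C10 (CIP E) and a cis-fused lactone.

**Step 1**
Reactants: 1 (S)-citronellal
Product: 3 (S)-6,6-dimethoxy-4-methylhexanal, via citronellal dimethyl acetal 2 (not isolated)
Conditions: HC(OMe)3, MeOH, p-TsOH (cat.), rt; NaHCO3; then O3, CH2Cl2/MeOH, −78 °C; Me2S, −78 °C → rt
Reagents that add atoms: trimethyl orthoformate, COC(OC)OC; ozone, [O-][O+]=O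
Why: Acid-catalysed acetalisation masks the C6 aldehyde and ozonolysis with reductive work-up cleaves the trisubstituted alkene to the C1 aldehyde, leaving the C4 stereocentre of (S)-citronellal untouched.

**Step 2**
Reactants: 4 (S)-5-(hydroxymethyl)dihydrofuran-2(3H)-one
Product: 5 (S)-5-[(triethylsilyloxy)methyl]dihydrofuran-2(3H)-one
Conditions: TESCl, imidazole, CH2Cl2, 0 °C → rt
Reagents that add atoms: chlorotriethylsilane, CC[Si](Cl)(CC)CC
Why: Routine silylation; a primary TES ether is chosen because it can later be oxidised directly to the aldehyde.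

**Step 3**
Reactants: 5 (S)-5-[(triethylsilyloxy)methyl]dihydrofuran-2(3H)-one; 3 (S)-6,6-dimethoxy-4-methylhexanal
Product: 8 (3E,5S)-3-[(4S)-6,6-dimethoxy-4-methylhexylidene]-5-[(triethylsilyloxy)methyl]dihydrofuran-2(3H)-one, via enol phosphate 6 (not isolated), via lithiated phosphono lactone 7 (not isolated)
Conditions: LDA, THF, −78 °C; ClP(O)(OEt)2; LDA, −78 → 0 °C; then 3, −78 °C → rt
Reagents that add atoms: diethyl chlorophosphate, CCOP(Cl)(=O)OCC (its phosphoryl group is carried by 6 and 7 only and is not retained in 8)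
Why: One-flask enolate O-phosphorylation, 1,3-O→C phosphoryl shift (vinyl phosphate to phosphonate rearrangement) and Horner–Wadsworth–Emmons olefination give the alkylidene lactone; the favoured E isomer (chain trans to C=O) fixes C2 cis to C9, and any minor Z isomer is removed by chromatography.

**Step 4**
Reactants: 8 (3E,5S)-3-[(4S)-6,6-dimethoxy-4-methylhexylidene]-5-[(triethylsilyloxy)methyl]dihydrofuran-2(3H)-one
Product: 9 (2S,4E,8S)-4-(hydroxymethyl)-10,10-dimethoxy-8-methyl-1-(triethylsilyloxy)dec-4-en-2-ol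
Conditions: DIBAL-H (4 eq), CH2Cl2, −78 → 0 °C; Rochelle salt
Reagents that add atoms: none
Why: DIBAL-H reduction of the conjugated lactone (1,2-reduction) releases C14 as a primary allylic alcohol and C8 as a secondary alcohol with alkene geometry and C8 configuration unchanged.

**Step 5**
Reactants: 10 glycolic acid
Product: 12 (tert-butyldimethylsilyloxy)acetic acid, via bis-silylated glycolate 11 (not isolated)
Conditions: TBSCl (2.2 eq), imidazole, DMF, rt; then THF/H2O, AcOH (cat.), 0 °C
Reagents that add atoms: tert-butyldimethylsilyl chloride, CC(C)(C)[Si](C)(C)Cl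
Why: Exhaustive silylation followed by selective hydrolysis of the much more labile silyl ester gives the O-protected acid.

**Step 6**
Reactants: 9 (2S,4E,8S)-4-(hydroxymethyl)-10,10-dimethoxy-8-methyl-1-(triethylsilyloxy)dec-4-en-2-ol; 12 (tert-butyldimethylsilyloxy)acetic acid
Product: 14 (2S,4E,8S)-4-(acetoxymethyl)-10,10-dimethoxy-8-methyl-1-(triethylsilyloxy)dec-4-en-2-yl (tert-butyldimethylsilyloxy)acetate, via C14 monoacetate 13 (not isolated)
Conditions: AcCl (1.05 eq), 2,4,6-collidine, CH2Cl2, −78 °C; then 12, EDC·HCl, DMAP (cat.), 0 °C → rt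
Reagents that add atoms: acetyl chloride, CC(Cl)=O
Why: AcCl/collidine at −78 °C acetylates only the primary allylic hydroxyl, and Steglich-type carbodiimide esterification then acylates the remaining secondary C8 hydroxyl with retention.

**Step 7**
Reactants: 14 (2S,4E,8S)-4-(acetoxymethyl)-10,10-dimethoxy-8-methyl-1-(triethylsilyloxy)dec-4-en-2-yl (tert-butyldimethylsilyloxy)acetate
Product: 15 (2S,4E,8S)-4-(acetoxymethyl)-10,10-dimethoxy-8-methyl-1-oxodec-4-en-2-yl (tert-butyldimethylsilyloxy)acetate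
Conditions: (COCl)2, DMSO, CH2Cl2, −78 → −40 °C; Et3N, −78 → 0 °C
Reagents that add atoms: none
Why: Under Swern conditions a primary TES ether is desilylated by the chlorosulfonium salt and oxidised directly to the aldehyde, while the TBS ether, esters and acetal survive and the low temperature protects the C8 stereocentre.

**Step 8**
Reactants: 15 (2S,4E,8S)-4-(acetoxymethyl)-10,10-dimethoxy-8-methyl-1-oxodec-4-en-2-yl (tert-butyldimethylsilyloxy)acetate; 16 methyl acrylate
Product: 17 methyl (3RS,4S,6E,10S)-6-(acetoxymethyl)-4-{[(tert-butyldimethylsilyloxy)acetyl]oxy}-3-hydroxy-12,12-dimethoxy-10-methyl-2-methylidenedodec-6-enoate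
Conditions: methyl acrylate (excess, neat), DABCO (1 eq), rt
Reagents that add atoms: none
Why: Morita–Baylis–Hillman reaction of the activated α-acyloxy aldehyde; the new carbinol centre is formed as a mixture, which does not matter because it becomes sp2 in step 9.

**Step 9**
Reactants: 17 methyl (3RS,4S,6E,10S)-6-(acetoxymethyl)-4-{[(tert-butyldimethylsilyloxy)acetyl]oxy}-3-hydroxy-12,12-dimethoxy-10-methyl-2-methylidenedodec-6-enoate
Product: 18 methyl (2Z,4S,6E,10S)-6-(acetoxymethyl)-2-(bromomethyl)-4-{[(tert-butyldimethylsilyloxy)acetyl]oxy}-12,12-dimethoxy-10-methyldodeca-2,6-dienoate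
Conditions: NBS, Me2S, CH2Cl2, −20 °C → rt
Reagents that add atoms: N-bromosuccinimide, O=C1CCC(=O)N1Br
Why: Corey–Kim-type activation of the allylic alcohol and SN2' attack of bromide give the transposed allylic bromide as the Z isomer (CH2Br cis to C8), the usual outcome for Baylis–Hillman adducts.

**Step 10**
Reactants: 18 methyl (2Z,4S,6E,10S)-6-(acetoxymethyl)-2-(bromomethyl)-4-{[(tert-butyldimethylsilyloxy)acetyl]oxy}-12,12-dimethoxy-10-methyldodeca-2,6-dienoate
Product: 19 methyl (2Z,4S,6E,10S)-6-(acetoxymethyl)-2-(bromomethyl)-4-(glycoloyloxy)-10-methyl-12-oxododeca-2,6-dienoate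
Conditions: 48% aq. HF, MeCN, 0 °C → rt
Reagents that add atoms: water, O
Why: Aqueous HF hydrolyses the dimethyl acetal and cleaves the primary TBS ether in one operation, leaving the esters and the allylic bromide intact; the product is used at once.

**Step 11**
Reactants: 19 methyl (2Z,4S,6E,10S)-6-(acetoxymethyl)-2-(bromomethyl)-4-(glycoloyloxy)-10-methyl-12-oxododeca-2,6-dienoate
Product: 21 (4S,6S,7S,8S)-14-acetoxy-8-(glycoloyloxy)germacra-1(10)E,11(13)-dien-12,6-olide (target), via hydroxy ester 20 (not isolated)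
Conditions: CrCl2 (8 eq), THF, rt, syringe-pump addition (final 2 mM); aq. NH4Cl; PPTS (cat.), CH2Cl2, rt
Reagents that add atoms: none
Why: Intramolecular Nozaki–Hiyama (Barbier-type) allylation: the Z-allyl-chromium adds through C7 to the C6 aldehyde in a chair Zimmerman–Traxler transition state (6,7-syn, hence cis-lactone) on the face anti to the C8–O bond with H8 eclipsing the allyl unit (A(1,3) control), which is expected to give 6S,7S from 8S, and the C6 alkoxide then lactonises onto the methyl ester.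

**Compound list**
1 | (S)-citronellal | O=CC[C@@H](C)CCC=C(C)C | starting material
2 | (S)-8,8-dimethoxy-2,6-dimethyloct-2-ene (citronellal dimethyl acetal) | COC(OC)C[C@@H](C)CCC=C(C)C | intermediate
3 | (S)-6,6-dimethoxy-4-methylhexanal | COC(OC)C[C@@H](C)CCC=O | intermediate
4 | (S)-5-(hydroxymethyl)dihydrofuran-2(3H)-one | O=C1CC[C@@H](CO)O1 | starting material
5 | (S)-5-[(triethylsilyloxy)methyl]dihydrofuran-2(3H)-one | O=C1CC[C@@H](CO[Si](CC)(CC)CC)O1 | intermediate
6 | diethyl (5S)-5-[(triethylsilyloxy)methyl]-4,5-dihydrofuran-2-yl phosphate | CCOP(=O)(OCC)OC1=CC[C@@H](CO[Si](CC)(CC)CC)O1 | intermediate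
7 | diethyl {(5S)-2-oxo-5-[(triethylsilyloxy)methyl]tetrahydrofuran-3-yl}phosphonate (present as its lithium enolate) | CCOP(=O)(OCC)C1C[C@@H](CO[Si](CC)(CC)CC)OC1=O | intermediate
8 | (3E,5S)-3-[(4S)-6,6-dimethoxy-4-methylhexylidene]-5-[(triethylsilyloxy)methyl]dihydrofuran-2(3H)-one | O=C1O[C@H](CO[Si](CC)(CC)CC)C/C1=C\CC[C@H](C)CC(OC)OC | intermediate
9 | (2S,4E,8S)-4-(hydroxymethyl)-10,10-dimethoxy-8-methyl-1-(triethylsilyloxy)dec-4-en-2-ol | OC/C(C[C@H](O)CO[Si](CC)(CC)CC)=C/CC[C@H](C)CC(OC)OC | intermediate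
10 | glycolic acid | OCC(=O)O | starting material
11 | tert-butyldimethylsilyl (tert-butyldimethylsilyloxy)acetate | CC(C)(C)[Si](C)(C)OCC(=O)O[Si](C)(C)C(C)(C)C | intermediate
12 | (tert-butyldimethylsilyloxy)acetic acid | CC(C)(C)[Si](C)(C)OCC(=O)O | intermediate
13 | (2E,6S)-2-[(2S)-2-hydroxy-3-(triethylsilyloxy)propyl]-8,8-dimethoxy-6-methyloct-2-en-1-yl acetate | CC(=O)OC/C(C[C@H](O)CO[Si](CC)(CC)CC)=C/CC[C@H](C)CC(OC)OC | intermediate
14 | (2S,4E,8S)-4-(acetoxymethyl)-10,10-dimethoxy-8-methyl-1-(triethylsilyloxy)dec-4-en-2-yl (tert-butyldimethylsilyloxy)acetate | CC(=O)OC/C(C[C@H](OC(=O)CO[Si](C)(C)C(C)(C)C)CO[Si](CC)(CC)CC)=C/CC[C@H](C)CC(OC)OC | intermediate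
15 | (2S,4E,8S)-4-(acetoxymethyl)-10,10-dimethoxy-8-methyl-1-oxodec-4-en-2-yl (tert-butyldimethylsilyloxy)acetate | CC(=O)OC/C(C[C@H](OC(=O)CO[Si](C)(C)C(C)(C)C)C=O)=C/CC[C@H](C)CC(OC)OC | intermediate
16 | methyl acrylate | C=CC(=O)OC | starting material
17 | methyl (3RS,4S,6E,10S)-6-(acetoxymethyl)-4-{[(tert-butyldimethylsilyloxy)acetyl]oxy}-3-hydroxy-12,12-dimethoxy-10-methyl-2-methylidenedodec-6-enoate | C=C(C(=O)OC)C(O)[C@@H](OC(=O)CO[Si](C)(C)C(C)(C)C)C/C(COC(C)=O)=C\CC[C@H](C)CC(OC)OC | intermediate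
18 | methyl (2Z,4S,6E,10S)-6-(acetoxymethyl)-2-(bromomethyl)-4-{[(tert-butyldimethylsilyloxy)acetyl]oxy}-12,12-dimethoxy-10-methyldodeca-2,6-dienoate | BrC/C(C(=O)OC)=C\[C@@H](OC(=O)CO[Si](C)(C)C(C)(C)C)C/C(COC(C)=O)=C\CC[C@H](C)CC(OC)OC | intermediate
19 | methyl (2Z,4S,6E,10S)-6-(acetoxymethyl)-2-(bromomethyl)-4-(glycoloyloxy)-10-methyl-12-oxododeca-2,6-dienoate | BrC/C(C(=O)OC)=C\[C@@H](OC(=O)CO)C/C(COC(C)=O)=C\CC[C@H](C)CC=O | intermediate
20 | methyl 2-[(1S,2S,4E,8S,10S)-4-(acetoxymethyl)-2-(glycoloyloxy)-10-hydroxy-8-methylcyclodec-4-en-1-yl]prop-2-enoate | COC(=O)C(=C)[C@@H]1[C@@H](OC(=O)CO)C/C(COC(C)=O)=C\CC[C@H](C)C[C@@H]1O | intermediate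
21 | (4S,6S,7S,8S)-14-acetoxy-8-(glycoloyloxy)germacra-1(10)E,11(13)-dien-12,6-olide | C=C1C(=O)O[C@H]2C[C@@H](C)CC/C=C(/COC(C)=O)C[C@H](OC(=O)CO)[C@@H]12 | target

**Totals**
Total step count: 11. Longest linear sequence: 9 steps (1, 3, 4, 6, 7, 8, 9, 10, 11 from (S)-citronellal; steps 2 and 5 are side branches).

**Three steps most likely to fail**

Step 11 (ring closure). The allyl-chromium carries an acyloxy group at C8 and may undergo 1,4-elimination to a diene, be reduced, or oligomerise before it finds the aldehyde; the facial selectivity is also a prediction. Fallback: replace the reductive metal by an allylboration. It sets out from 17, which is acetylated (Ac2O, pyridine, DMAP) to the Baylis–Hillman acetate F1. Copper-catalysed conjugate borylation with loss of acetate (B2pin2, CuCl, KOAc, DMF) then gives the pinacol allylboronate F2, with CH2Bpin cis to C8. Aqueous HF in MeCN unmasks the aldehyde and the glycolate hydroxyl to give the aldehyde allylboronate F3. Heating F3 in dilute toluene (80 °C, or Sc(OTf)3 catalysis at rt) effects the intramolecular allylboration through the same chair arrangement, and after aqueous work-up the route is rejoined at 20, which lactonises to 21 as in step 11.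

Step 8 (Baylis–Hillman). The amine and the long reaction time may cause O8→O7 acyl migration in the adduct or epimerisation of the α-acyloxy aldehyde. Fallback: an amine-free tandem Michael–aldol route. It sets out from 15: Me2AlSePh (from Me3Al and PhSeH) adds to methyl acrylate at −78 °C and the aluminium enolate is trapped by 15 to give the β-phenylseleno aldol adduct F4. Oxidation with H2O2/pyridine at 0 °C and selenoxide syn-elimination then return to the route at 17.

Step 3 (olefination). The lithium phosphonate anion may give a poor E/Z ratio or enolise aldehyde 3. Fallback: aldol condensation under thermodynamic control. It sets out from 5: the lithium enolate (LDA, THF, −78 °C) adds to 3 to give the β-hydroxy lactone F5 as a diastereomer mixture. Mesylation (MsCl, Et3N) and E1cB elimination with DBU give the E-alkylidene lactone, rejoining the route at 8.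

**Further compounds**
F1 | step 11 | methyl (3RS,4S,6E,10S)-3-acetoxy-6-(acetoxymethyl)-4-{[(tert-butyldimethylsilyloxy)acetyl]oxy}-12,12-dimethoxy-10-methyl-2-methylidenedodec-6-enoate | C=C(C(=O)OC)C(OC(C)=O)[C@@H](OC(=O)CO[Si](C)(C)C(C)(C)C)C/C(COC(C)=O)=C\CC[C@H](C)CC(OC)OC
F2 | step 11 | methyl (2E,4S,6E,10S)-6-(acetoxymethyl)-4-{[(tert-butyldimethylsilyloxy)acetyl]oxy}-12,12-dimethoxy-10-methyl-2-[(4,4,5,5-tetramethyl-1,3,2-dioxaborolan-2-yl)methyl]dodeca-2,6-dienoate | CC1(C)OB(OC1(C)C)C/C(C(=O)OC)=C\[C@@H](OC(=O)CO[Si](C)(C)C(C)(C)C)C/C(COC(C)=O)=C\CC[C@H](C)CC(OC)OC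
F3 | step 11 | methyl (2E,4S,6E,10S)-6-(acetoxymethyl)-4-(glycoloyloxy)-10-methyl-12-oxo-2-[(4,4,5,5-tetramethyl-1,3,2-dioxaborolan-2-yl)methyl]dodeca-2,6-dienoate | CC1(C)OB(OC1(C)C)C/C(C(=O)OC)=C\[C@@H](OC(=O)CO)C/C(COC(C)=O)=C\CC[C@H](C)CC=O
F4 | step 8 | methyl (4S,6E,10S)-6-(acetoxymethyl)-4-{[(tert-butyldimethylsilyloxy)acetyl]oxy}-3-hydroxy-12,12-dimethoxy-10-methyl-2-[(phenylselanyl)methyl]dodec-6-enoate | COC(=O)C(C[Se]c1ccccc1)C(O)[C@@H](OC(=O)CO[Si](C)(C)C(C)(C)C)C/C(COC(C)=O)=C\CC[C@H](C)CC(OC)OC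
F5 | step 3 | (5S)-3-[(4S)-1-hydroxy-6,6-dimethoxy-4-methylhexyl]-5-[(triethylsilyloxy)methyl]dihydrofuran-2(3H)-one | O=C1O[C@H](CO[Si](CC)(CC)CC)CC1C(O)CC[C@H](C)CC(OC)OC
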